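## Analysis of the target

The target is a type B polyprenylated acylphloroglucinol built on a bicyclo[3.3.1]non-3-ene-2,9-dione. Numbering used throughout: C1 is the bridgehead next to the gem-dimethyl carbon C8, C2–C3–C4 is the enolised β-diketone bridge (C2 ketone, C4 enol, C3 carrying the 3,4-dihydroxybenzoyl group), C5 is the second bridgehead, C6 is CH2, C7 carries the geranyl chain (side-chain carbons C1′, C2′ …), and C9 is the bridging ketone. There are three stereocentres, (1S,5S,7S) in the tautomer drawn. C1 and C5 are quaternary bridgeheads, each carrying a prenyl group, and are locked to each other by the bicycle. C7 is the only independent relative element: its geranyl group is endo, that is, on the side of the C2–C4 bridge. The six ring atoms C1, C2, C3, C4, C5 and C9, with their three oxygens and the C3 aroyl group, are a dearomatised 3,5-diprenylated 2,4,6-trihydroxybenzophenone. The bridge C6–C7–C8 spans the two prenylated carbons of that arene, which is C2v-symmetric before the bridge is attached. The hard points are the C1–C8 bond between two fully substituted carbons, the two quaternary centres flanking C9, and the 7-endo configuration, which an epimerisable C7 substituent tends to leave for exo. Absolute control is also hard because the core has no stereocentre outside this triad. Sensitive groups are four trisubstituted alkenes (acid closes the C4 enol onto them), the E-configured C2′=C3′ bond, the oxidisable catechol, and the acidic, chelating β-triketone.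

## Retrosynthetic reasoning

**26 ⇒ 25 ⇒ 24.** The last operations only unmask. 26 comes from its C4 methyl enol ether 25 by O–CH3 cleavage. 25 comes from 24 by replacing the C1′ oxygen with hydrogen through a π-allyl intermediate. The catechol is carried as two allyl ethers so that the same zerovalent-palladium/hydride step removes them and no separate deprotection is needed. The enol is methylated at this stage because a free C3 enolate would attack the C1′ π-allyl and close an unwanted cage.

**24 ⇒ 22 ⇒ 21 + 20; 21 ⇒ 14; 20 ⇒ 18.** The geranyl chain is cut at C1′–C2′. The E-trisubstituted alkene then arrives intact as the alkenylcerium reagent 20, made from the alkenyl iodide 18, and C1′ becomes a formyl carbon on C7. A 7-endo formyl group next to the C3 enolate is exactly what the adamantane 14 releases when it is deprotonated at the carbinol oxygen: retro-aldol cleavage of the C3–C1′ bond gives the lithium triketonate 21. The forward step must open 14 with one equivalent of lithium amide and trap 21 with 20 before C7 can epimerise. The enolate 21 is never protonated to the free aldehyde 13, which occurs only as a transient in the annulation below.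

**14 ⇒ 6 + 11 (key disconnection).** Three bonds are cut: C1–C8, C5–C6 and the temporary C3–C1′ bond. What remains is the flat, symmetric arene 6 and the enal 11, whose β-carbon is C8, α-carbon C7, acetoxymethyl carbon C6 and formyl carbon C1′. The cut is made here because it removes the vicinal quaternary bond, both bridgeheads and the ring in one step. It also turns the stereochemical problem into a single desymmetrisation that a chiral cation can control, and the aldol cage fixes the otherwise labile 7-endo centre. The forward reaction must select the two prenylated carbons over the aroyl-bearing carbon, C over O, one enantiotopic face at the reacting carbon, and kinetic exo protonation at C7.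

**6 ⇒ 5 ⇒ 2 + 3; 2 ⇒ 1.** The prenyl groups on the aromatic carbons are removed (double C-prenylation of 5 forward). The benzophenone 5 is cut at the aryl–carbonyl bond into 3 and the nitrile 2 (Houben–Hoesch acylation forward), and 2 comes from 1 by double O-allylation.

**11 ⇒ 10 ⇒ 8 ⇒ 7.** The enal is traced to the symmetric diol 8 by oxidation-state and acyl adjustments (mono-acetylation through the cyclic ortho ester 9, then allylic oxidation). 8 comes from the commercial alkylidene malonate 7 by 1,2-reduction.

**18 ⇒ 16 ⇒ 15.** The E-alkenyl iodide is cut across the C–I and C–CH3 bonds (syn carbometallation/iodination of the alkyne 16). 16 comes from the bromide 15 by alkynylation.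

## Alternatives that were turned down

**Alternative 1:** (the textbook route) Cut C1–C2 and C4–C5, the two bonds joining the β-diketone bridge to a preformed cyclohexanone. Forward key step: Effenberger-type two-fold C-acylation of the methyl enol ether A1 by a malonyl bis-electrophile to give the bicyclic trione A2, followed by bridgehead C5 prenylation and C3 aroylation. It was turned down for these reasons:
- The annulation creates no control element for C7. The malonyl bridge must form diaxially, and for the 7-endo series it must form on the face cis to the geranyl group, which the substrate does not favour.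
- A1 itself needs an enantioselective construction of C7 next to the gem-dimethyl carbon, which takes several steps.
- Bridgehead deprotonation and C3 metalation add further strongly basic steps.
- The stereotriad is set in three separate events over a long linear sequence.

**Alternative 2:** Cut only C1–C8 (biomimetic). Forward key step: protic-acid ionisation of the isopropenyl group of the dearomatised trione A3 to the tertiary C8 cation, which is captured by C1. It was turned down for these reasons:
- The quaternary C5 of A3 must be made by alkylating the symmetric arene with an electrophile whose only stereocentre (C7) is β to the reacting carbon, so both C5 epimers are expected.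
- Only one epimer can give the 7-endo product, and it must cyclise through a boat-like or axial-geranyl transition state.
- That cyclisation competes with O-capture, with closure at the aroyl-bearing carbon, and with protonation of the other five alkenes.
- At best half of the advanced material is usable, and the stereocentres are not set as a group.

**Alternative 3:** Cut C1–C8 by a [3,3] shift and C5–C6 by π-allyl alkylation. Forward key steps: dearomative Claisen rearrangement of the aryl ether A4 (silyl-protected catechol), then zerovalent-palladium ring closure to the 7-methylene bicycle A5. Exo-face hydroboration and B-alkyl Suzuki coupling with 18 would then set the 7-endo geranyl group. The route is short and needs no deoxygenation at C1′. It was turned down for these reasons: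
- The sigmatropic step is the desymmetrising event, and it has no handle for absolute control. The allyl unit is achiral, and the ether oxygen has no neighbouring donor for a chiral Lewis acid. A5 would therefore be racemic.
- Zerovalent palladium can re-ionise the allylic C1–C8 bond and erode the quaternary–quaternary connectivity.
- Hydroboration forces silyl protection of the catechol, which does not survive the aqueous base of the C-prenylation.

Key step: step 7

Remark 1: the sense of induction of the cinchonidinium catalyst in step 7 is assumed to give the (1S,5S) core; if it gives the opposite sense, the pseudoenantiomeric cinchoninium catalyst is used.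
Remark 2: the carbinol centre C1′ is of no consequence; 14 is written with OH anti to the C8 methyl groups, and 22–24 are epimer mixtures with that centre left undefined.
Remark 3: O-methylation in step 11 may also give the C2–O-methyl regioisomer; the C4 isomer is written, and both converge in step 13.
Remark 4: 12 and 13 are written in their neutral forms although they are present as caesium salts in step 7; 21 is written as the lithium salt because it is the species that reacts in step 10.

## Route

Step 1
Reactants: 1 3,4-dihydroxybenzonitrile
Product: 2 3,4-bis(allyloxy)benzonitrile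
Conditions: allyl bromide (2.4 equiv), K2CO3, DMF, 60 °C
Reagents that add atoms: allyl bromide, C=CCBr
Why: Williamson etherification of both phenols; the allyl ethers tolerate all later basic and organometallic steps and are removed without an extra step in step 12.

Step 2
Reactants: 2 3,4-bis(allyloxy)benzonitrile; 3 phloroglucinol
Product: 5 [3,4-bis(allyloxy)phenyl](2,4,6-trihydroxyphenyl)methanone, via ketiminium chloride 4 (not isolated)
Conditions: ZnCl2, HCl (gas), Et2O, 0 °C to rt; then H2O, reflux
Reagents that add atoms: water, O
Why: Houben–Hoesch acylation; the nitrilium ion from 2 attacks the very electron-rich 3 once, the ketiminium salt 4 precipitates, and hydrolysis gives the ketone.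

Step 3
Reactants: 5 [3,4-bis(allyloxy)phenyl](2,4,6-trihydroxyphenyl)methanone
Product: 6 [3,4-bis(allyloxy)phenyl][2,4,6-trihydroxy-3,5-bis(3-methylbut-2-enyl)phenyl]methanone
Conditions: prenyl bromide (2.2 equiv), 5% aq. KOH, 0 °C
Reagents that add atoms: prenyl bromide, CC(C)=CCBr
Why: C-alkylation of the acylphloroglucinol phenolate in water, where hydrogen bonding suppresses O-alkylation; the two free ring positions are the only C-nucleophilic sites, and rearomatisation gives the 3,5-diprenyl arene.

Step 4
Reactants: 7 diethyl 2-(propan-2-ylidene)propanedioate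
Product: 8 2-(propan-2-ylidene)propane-1,3-diol
Conditions: i-Bu2AlH (4.5 equiv), CH2Cl2, −78 to 0 °C; Rochelle salt work-up
Reagents that add atoms: none
Why: 1,2-reduction of both esters of an alkylidene malonate; the β,β-dimethyl substitution disfavours conjugate reduction.

Step 5
Reactants: 8 2-(propan-2-ylidene)propane-1,3-diol
Product: 10 2-(hydroxymethyl)-3-methylbut-2-enyl acetate, via cyclic ortho ester 9 (not isolated)
Conditions: MeC(OMe)3, pyridinium p-toluenesulfonate (cat.), CH2Cl2, rt; then H2O
Reagents that add atoms: trimethyl orthoacetate, CC(OC)(OC)OC; water, O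
Why: Mono-acylation of a symmetric 1,3-diol through its cyclic ortho ester, whose hydrolytic opening can give only the mono-acetate.

Step 6
Reactants: 10 2-(hydroxymethyl)-3-methylbut-2-enyl acetate
Product: 11 2-formyl-3-methylbut-2-enyl acetate
Conditions: MnO2 (activated, excess), CH2Cl2, rt
Reagents that add atoms: none
Why: Chemoselective oxidation of the allylic alcohol to the enal; the allylic acetate is untouched.

Step 7
Reactants: 6 [3,4-bis(allyloxy)phenyl][2,4,6-trihydroxy-3,5-bis(3-methylbut-2-enyl)phenyl]methanone; 11 2-formyl-3-methylbut-2-enyl acetate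
Product: 14 adamantane alcohol (aldol cage closed by a C3–C1′ bond; C1′ is CH–OH), via dearomatised acrolein adduct 12 (not isolated), via bicyclic 7-endo aldehyde 13 (not isolated)
Conditions: 2,7-bis[(O-allylcinchonidinium-N-yl)methyl]naphthalene dibromide (0.25 equiv), CsOH·H2O, 4 Å MS, CH2Cl2, −50 °C; then aq. NH4Cl
Reagents that add atoms: none
Why: Ion-pair (phase-transfer) catalysed alkylative dearomatisation–annulation, a known cascade for 3,5-diprenylated aroylphloroglucinols with 2-(acyloxymethyl) enals of this type: the phenolate of 6 adds through one prenylated ring carbon to the β-carbon of 11 (C8), acetate is expelled (E1cB) to give the 2-substituted acrolein 12, and the second prenylated carbon adds to the new methylene (C6). This second conjugate addition closes the carbocycle C5–C6–C7–C8–C1–C9 in a 6-endo-trig mode; the resulting aldehyde enolate is protonated at C7 to give 13, whose C3 enolate then adds to the endo formyl group (6-exo-trig) to close the cage of 14. C1 is set in the first, enantio-determining C–C bond formation, where the chiral bis-ammonium cation differentiates the two enantiotopic faces at each prenylated carbon of the C2v-symmetric phenolate; C5 follows necessarily, because the three-atom tether reaches the second carbon only on the same face. C7 is set by kinetic protonation of the exocyclic enolate from the convex exo face, which places the formyl group endo. The aldol closure is possible only for this epimer and removes it from any epimerisation equilibrium; C3 is dictated by the cage. Required selectivities are C- over O-alkylation (conjugate addition is soft and O-adducts revert), reaction at the two prenyl-bearing carbons and not at the aroyl-bearing carbon (the least nucleophilic site of the chelated triketone, engaged only in the final aldol), and low temperature so that C7 does not equilibrate to the exo aldehyde.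

Step 8
Reactants: 15 5-bromo-2-methylpent-2-ene
Product: 16 6-methylhept-5-en-1-yne
Conditions: lithium acetylide–ethylenediamine complex, DMSO, 10 °C to rt
Reagents that add atoms: lithium acetylide–ethylenediamine complex, [Li+].[C-]#C.NCCN
Why: SN2 alkynylation of a primary homoallylic bromide.

Step 9
Reactants: 16 6-methylhept-5-en-1-yne
Product: 18 (E)-1-iodo-2,6-dimethylhepta-1,5-diene, via alkenylalane 17 (not isolated)
Conditions: AlMe3 (2 equiv), Cp2ZrCl2 (0.25 equiv), CH2Cl2, 0 °C to rt; then I2, THF, −30 to 0 °C
Reagents that add atoms: trimethylaluminium, C[Al](C)C; iodine, II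
Why: Negishi zirconium-catalysed carboalumination adds CH3 and Al syn across the terminal alkyne with Al at the terminus; iodinolysis with retention gives the E-iodide that carries the C2′=C3′ geometry of the geranyl chain.

Step 10
Reactants: 14 adamantane alcohol; 18 (E)-1-iodo-2,6-dimethylhepta-1,5-diene
Product: 22 3-[3,4-bis(allyloxy)benzoyl]-4-hydroxy-7-endo-[(2E)-1-hydroxy-3,7-dimethylocta-2,6-dienyl]-8,8-dimethyl-1,5-bis(3-methylbut-2-enyl)bicyclo[3.3.1]non-3-ene-2,9-dione (carbinol epimers), via alkenyllithium 19 (not isolated), via alkenylcerium dichloride 20 (not isolated), via lithium enolate of the ring-opened 7-endo aldehyde 21 (not isolated)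
Conditions: 18 (3 equiv), t-BuLi (2 equiv per iodide), Et2O, −78 °C; CeCl3, THF, −78 °C; then 14 pretreated with LiN(SiMe3)2 (1.0 equiv), THF, −78 °C; aq. NH4Cl
Reagents that add atoms: none
Why: One-pot retro-aldol/alkenyl-cerium addition, known for this cage type: deprotonation of 14 at the carbinol oxygen triggers fragmentation of the C3–C1′ bond to the stabilised lithium triketonate 21, which carries the 7-endo formyl group and is not protonated before the weakly basic organocerium 20 adds to that aldehyde faster than C7 can enolise. The enolate charge of 21 protects the ring carbonyls, and C7 keeps the endo configuration set in step 7.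

Step 11
Reactants: 22 allylic alcohol (carbinol epimers)
Product: 24 C4 methyl enol ether C1′ methyl carbonate of 22, via methyl enol ether alcohol 23 (not isolated)
Conditions: Me3SiCHN2, i-Pr2NEt, MeCN/MeOH, 0 °C to rt; evaporate; ClCO2Me, pyridine, DMAP, CH2Cl2, 0 °C to rt
Reagents that add atoms: (trimethylsilyl)diazomethane, C[Si](C)(C)C=[N+]=[N-]; methyl chloroformate, COC(Cl)=O
Why: O-methylation of the acidic enol masks the C3 nucleophile. Acylation of the neutral alcohol (no alkoxide, so no transetherification onto C4) then installs the allylic leaving group.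

Step 12
Reactants: 24 methyl enol ether methyl carbonate
Product: 25 3-(3,4-dihydroxybenzoyl)-7-endo-[(2E)-3,7-dimethylocta-2,6-dienyl]-4-methoxy-8,8-dimethyl-1,5-bis(3-methylbut-2-enyl)bicyclo[3.3.1]non-3-ene-2,9-dione
Conditions: Pd(PPh3)4 (0.1 equiv), Bu3SnH (4 equiv, slow addition), AcOH, CH2Cl2, rt
Reagents that add atoms: none
Why: Tsuji–Trost-type reductive cleavage: zerovalent palladium ionises the allylic carbonate, and hydride is delivered to the less substituted terminus C1′, which keeps the trisubstituted C2′=C3′ alkene and its E geometry. The same catalyst/hydride pair cleaves both aryl allyl ethers to propene and the free catechol.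

Step 13
Reactants: 25 C4 methyl enol ether of the target
Product: 26 (1S,5S,7S)-3-(3,4-dihydroxybenzoyl)-7-[(2E)-3,7-dimethylocta-2,6-dienyl]-4-hydroxy-8,8-dimethyl-1,5-bis(3-methylbut-2-enyl)bicyclo[3.3.1]non-3-ene-2,9-dione (target)
Conditions: LiCl, DMSO, 120 °C, argon; then dilute aq. HCl at 0 °C
Reagents that add atoms: none
Why: SN2 demethylation of the vinylogous methyl ester by chloride, the standard non-acidic unmasking of this enol; no stereocentre is epimerisable and the alkenes are not exposed to acid.

## Compound list

1 | 3,4-dihydroxybenzonitrile | N#Cc1ccc(O)c(O)c1 | starting material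
2 | 3,4-bis(allyloxy)benzonitrile | N#Cc1ccc(OCC=C)c(OCC=C)c1 | intermediate
3 | phloroglucinol (benzene-1,3,5-triol) | Oc1cc(O)cc(O)c1 | starting material
4 | [3,4-bis(allyloxy)phenyl](2,4,6-trihydroxyphenyl)methaniminium chloride | [NH2+]=C(c1ccc(OCC=C)c(OCC=C)c1)c1c(O)cc(O)cc1O.[Cl-] | intermediate
5 | [3,4-bis(allyloxy)phenyl](2,4,6-trihydroxyphenyl)methanone | O=C(c1ccc(OCC=C)c(OCC=C)c1)c1c(O)cc(O)cc1O | intermediate
6 | [3,4-bis(allyloxy)phenyl][2,4,6-trihydroxy-3,5-bis(3-methylbut-2-enyl)phenyl]methanone | O=C(c1ccc(OCC=C)c(OCC=C)c1)c1c(O)c(CC=C(C)C)c(O)c(CC=C(C)C)c1O | intermediate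
7 | diethyl 2-(propan-2-ylidene)propanedioate | CCOC(=O)C(=C(C)C)C(=O)OCC | starting material
8 | 2-(propan-2-ylidene)propane-1,3-diol | CC(C)=C(CO)CO | intermediate
9 | 2-methoxy-2-methyl-5-(propan-2-ylidene)-1,3-dioxane | COC1(C)OCC(=C(C)C)CO1 | intermediate
10 | 2-(hydroxymethyl)-3-methylbut-2-enyl acetate | CC(=O)OCC(CO)=C(C)C | intermediate
11 | 2-formyl-3-methylbut-2-enyl acetate | CC(=O)OCC(C=O)=C(C)C | intermediate
12 | 2-[3,4-bis(allyloxy)benzoyl]-6-(3-formyl-2-methylbut-3-en-2-yl)-3,5-dihydroxy-4,6-bis(3-methylbut-2-enyl)cyclohexa-2,4-dien-1-one (quaternary carbon, the future C1, configured as in the target) | OC1=C(CC=C(C)C)C(O)=C(C(=O)c2ccc(OCC=C)c(OCC=C)c2)C(=O)[C@@]1(CC=C(C)C)C(C)(C)C(=C)C=O | intermediate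
13 | 3-[3,4-bis(allyloxy)benzoyl]-7-endo-formyl-4-hydroxy-8,8-dimethyl-1,5-bis(3-methylbut-2-enyl)bicyclo[3.3.1]non-3-ene-2,9-dione (C1, C5, C7 as in the target) | O=C[C@H]1C[C@]2(CC=C(C)C)C(=O)[C@@](CC=C(C)C)(C(=O)C(C(=O)c3ccc(OCC=C)c(OCC=C)c3)=C2O)C1(C)C | intermediate
14 | adamantane alcohol: aldol cage of 13 with a C3–C1′ bond, C1′ bearing OH, ketones at C2, C4 and C9, aroyl group on C3 | O[C@H]3[C@H]1C[C@]2(CC=C(C)C)C(=O)[C@@](CC=C(C)C)(C(=O)[C@@]3(C(=O)c4ccc(OCC=C)c(OCC=C)c4)C2=O)C1(C)C | intermediate
15 | 5-bromo-2-methylpent-2-ene | CC(C)=CCCBr | starting material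
16 | 6-methylhept-5-en-1-yne | CC(C)=CCCC#C | intermediate
17 | (E)-(2,6-dimethylhepta-1,5-dienyl)dimethylalane | CC(C)=CCC/C(C)=C/[Al](C)C | intermediate
18 | (E)-1-iodo-2,6-dimethylhepta-1,5-diene | CC(C)=CCC/C(C)=C/I | intermediate
19 | (E)-(2,6-dimethylhepta-1,5-dienyl)lithium | CC(C)=CCC/C(C)=C/[Li] | intermediate
20 | (E)-(2,6-dimethylhepta-1,5-dienyl)cerium dichloride | CC(C)=CCC/C(C)=C/[Ce](Cl)Cl | intermediate
21 | lithium 3-[3,4-bis(allyloxy)benzoyl]-7-endo-formyl-8,8-dimethyl-1,5-bis(3-methylbut-2-enyl)-2,9-dioxobicyclo[3.3.1]non-3-en-4-olate (lithium enolate of 13, formed by retro-aldol opening of 14) | [Li+].O=C[C@H]1C[C@]2(CC=C(C)C)C(=O)[C@@](CC=C(C)C)(C(=O)C(C(=O)c3ccc(OCC=C)c(OCC=C)c3)=C2[O-])C1(C)C | intermediate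
22 | 3-[3,4-bis(allyloxy)benzoyl]-4-hydroxy-7-endo-[(2E)-1-hydroxy-3,7-dimethylocta-2,6-dienyl]-8,8-dimethyl-1,5-bis(3-methylbut-2-enyl)bicyclo[3.3.1]non-3-ene-2,9-dione (carbinol epimers) | CC(C)=CCC/C(C)=C/C(O)[C@H]1C[C@]2(CC=C(C)C)C(=O)[C@@](CC=C(C)C)(C(=O)C(C(=O)c3ccc(OCC=C)c(OCC=C)c3)=C2O)C1(C)C | intermediate
23 | C4 methyl enol ether of 22 | CC(C)=CCC/C(C)=C/C(O)[C@H]1C[C@]2(CC=C(C)C)C(=O)[C@@](CC=C(C)C)(C(=O)C(C(=O)c3ccc(OCC=C)c(OCC=C)c3)=C2OC)C1(C)C | intermediate
24 | C4 methyl enol ether C1′ methyl carbonate of 22 | CC(C)=CCC/C(C)=C/C(OC(=O)OC)[C@H]1C[C@]2(CC=C(C)C)C(=O)[C@@](CC=C(C)C)(C(=O)C(C(=O)c3ccc(OCC=C)c(OCC=C)c3)=C2OC)C1(C)C | intermediate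
25 | 3-(3,4-dihydroxybenzoyl)-7-endo-[(2E)-3,7-dimethylocta-2,6-dienyl]-4-methoxy-8,8-dimethyl-1,5-bis(3-methylbut-2-enyl)bicyclo[3.3.1]non-3-ene-2,9-dione | CC(C)=CCC/C(C)=C/C[C@H]1C[C@]2(CC=C(C)C)C(=O)[C@@](CC=C(C)C)(C(=O)C(C(=O)c3ccc(O)c(O)c3)=C2OC)C1(C)C | intermediate
26 | (1S,5S,7S)-3-(3,4-dihydroxybenzoyl)-7-[(2E)-3,7-dimethylocta-2,6-dienyl]-4-hydroxy-8,8-dimethyl-1,5-bis(3-methylbut-2-enyl)bicyclo[3.3.1]non-3-ene-2,9-dione | CC(C)=CCC/C(C)=C/C[C@H]1C[C@]2(CC=C(C)C)C(=O)[C@@](CC=C(C)C)(C(=O)C(C(=O)c3ccc(O)c(O)c3)=C2O)C1(C)C | target

## Step count and least certain steps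

Total step count: 13. Longest linear sequence: 8 (steps 1, 2, 3, 7, 10, 11, 12, 13). The enal branch (steps 4–6) joins at step 7 and the alkenyl iodide branch (steps 8–9) at step 10.

**Step 7 (key step).** The most likely failure is insufficient discrimination between the two enantiotopic faces at each prenylated carbon in the first conjugate addition, because the bulkier, more electron-rich aroyl group changes the shape of the ion pair. Two further risks are drift of the C7 protonation toward the exo aldehyde, which cannot close to the cage, and second ring closure at the aroyl-bearing carbon. Fallback: the cascade is run from 6 and 11 with an achiral quaternary ammonium salt (Bu4NBr, CsOH·H2O). The relative configuration is substrate-controlled, so this should still give the cage as the racemate. The enantiomers of 14 are then separated by preparative chromatography on a chiral stationary phase. No new compound arises on this detour (F0), and the route is re-entered at 14.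

**Step 10.** The liberated formyl group sits next to the quaternary C8, so addition may be slow; the enolate 21 may then epimerise at C7 or re-close to the cage. Enolisation of the aldehyde by the organometallic would have the same effect. Fallback, setting out from 14 and returning at 25, with the C1′–C2′ bond made by sp3–sp2 cross-coupling and no oxygen left to remove:
- 14 is opened with LiN(SiMe3)2 (1.0 equiv) to the lithium enolate 21, whose formyl group is reduced in situ with LiBH4 to the 7-endo hydroxymethyl trione F1.
- Me3SiCHN2 gives its methyl enol ether F2.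
- I2, PPh3 and imidazole give the primary iodide F3.
- Zinc dust with LiCl gives the alkylzinc iodide F4.
- Negishi coupling with 18 (Pd(dppf)Cl2, THF) gives the O,O′-diallyl methyl enol ether F5.
- Pd(PPh3)4/Bu3SnH/AcOH removes the allyl groups and delivers 25.

**Step 12.** Hydride may be delivered to the tertiary terminus, giving the transposed alkene. Other risks are β-hydride elimination of the π-allyl complex to a diene, loss of E geometry through a σ-allyl species at the tertiary carbon, and incomplete cleavage of the aryl allyl ethers. Fallback, setting out from 23 (isolated in this case) and returning at 25, with radical instead of π-allyl deoxygenation: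
- 1,1′-Thiocarbonyldiimidazole and DMAP give the imidazolylthiocarbonate F6.
- Bu3SnH and AIBN in toluene at 80 °C reduce it through the allyl radical, which abstracts hydrogen at the less hindered C1′, to the O,O′-diallyl methyl enol ether F5.
- Pd(PPh3)4/Bu3SnH/AcOH then removes the allyl groups to give 25.

**Step 2.** Hydrochlorination or Lewis-acid-induced cleavage of the allyl ethers may occur during the long exposure to HCl/ZnCl2, and nitrilium formation from the electron-rich nitrile may be sluggish. Fallback, setting out from 3 and returning at 5, with an anionic instead of an electrophilic acylation: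
- 3 is converted with MOMCl and i-Pr2NEt into 1,3,5-tris(methoxymethoxy)benzene F7.
- Lithiation with n-BuLi (THF, 0 °C) and addition to the nitrile 2 give the ketimine F8.
- Aqueous HCl in MeOH at 50 °C hydrolyses the imine and removes the three acetals to give 5.

## Further compounds

F0 | step 7 | none | none
F1 | step 10 | 3-[3,4-bis(allyloxy)benzoyl]-4-hydroxy-7-endo-(hydroxymethyl)-8,8-dimethyl-1,5-bis(3-methylbut-2-enyl)bicyclo[3.3.1]non-3-ene-2,9-dione | OC[C@H]1C[C@]2(CC=C(C)C)C(=O)[C@@](CC=C(C)C)(C(=O)C(C(=O)c3ccc(OCC=C)c(OCC=C)c3)=C2O)C1(C)C
F2 | step 10 | C4 methyl enol ether of F1 | OC[C@H]1C[C@]2(CC=C(C)C)C(=O)[C@@](CC=C(C)C)(C(=O)C(C(=O)c3ccc(OCC=C)c(OCC=C)c3)=C2OC)C1(C)C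
F3 | step 10 | 7-endo-(iodomethyl) analogue of F2 | IC[C@H]1C[C@]2(CC=C(C)C)C(=O)[C@@](CC=C(C)C)(C(=O)C(C(=O)c3ccc(OCC=C)c(OCC=C)c3)=C2OC)C1(C)C
F4 | step 10 | alkylzinc iodide from F3 | I[Zn]C[C@H]1C[C@]2(CC=C(C)C)C(=O)[C@@](CC=C(C)C)(C(=O)C(C(=O)c3ccc(OCC=C)c(OCC=C)c3)=C2OC)C1(C)C
F5 | step 10 | 3-[3,4-bis(allyloxy)benzoyl]-7-endo-[(2E)-3,7-dimethylocta-2,6-dienyl]-4-methoxy-8,8-dimethyl-1,5-bis(3-methylbut-2-enyl)bicyclo[3.3.1]non-3-ene-2,9-dione | CC(C)=CCC/C(C)=C/C[C@H]1C[C@]2(CC=C(C)C)C(=O)[C@@](CC=C(C)C)(C(=O)C(C(=O)c3ccc(OCC=C)c(OCC=C)c3)=C2OC)C1(C)C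
F6 | step 12 | O-(C1′) 1H-imidazole-1-carbothioate of 23 | CC(C)=CCC/C(C)=C/C(OC(=S)n4ccnc4)[C@H]1C[C@]2(CC=C(C)C)C(=O)[C@@](CC=C(C)C)(C(=O)C(C(=O)c3ccc(OCC=C)c(OCC=C)c3)=C2OC)C1(C)C
F7 | step 2 | 1,3,5-tris(methoxymethoxy)benzene | COCOc1cc(OCOC)cc(OCOC)c1
F8 | step 2 | [3,4-bis(allyloxy)phenyl][2,4,6-tris(methoxymethoxy)phenyl]methanimine | N=C(c1ccc(OCC=C)c(OCC=C)c1)c1c(OCOC)cc(OCOC)cc1OCOC
A1 | alternative 1 | methyl enol ether of 4-geranyl-3,3-dimethyl-2-prenylcyclohexanone, (R)-configured at C4 (the future C7, arranged as in the target) | CC(C)=CCC/C(C)=C/C[C@H]1CCC(OC)=C(CC=C(C)C)C1(C)C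
A2 | alternative 1 | 7-endo-geranyl-4-hydroxy-8,8-dimethyl-1-prenylbicyclo[3.3.1]non-3-ene-2,9-dione (C5–H, C3–H) | CC(C)=CCC/C(C)=C/C[C@H]1C[C@@H]2C(=O)[C@@](CC=C(C)C)(C(=O)C=C2O)C1(C)C
A3 | alternative 2 | dearomatised 3,5-diprenyl aroylphloroglucinol carrying at C5 the (2-isopropenyl-5,9-dimethyldeca-4,8-dienyl) chain | O=C1C(CC=C(C)C)=C(O)C(C(=O)c2ccc(O)c(O)c2)=C(O)[C@]1(CC=C(C)C)C[C@H](C/C=C(\C)CCC=C(C)C)C(C)=C
A4 | alternative 3 | 4-O-[2-(chloromethyl)-3-methylbut-2-enyl] ether of the 3,5-diprenyl aroylphloroglucinol with bis(triisopropylsilyl)-protected catechol | CC(C)=C(CCl)COc1c(CC=C(C)C)c(O)c(C(=O)c2ccc(O[Si](C(C)C)(C(C)C)C(C)C)c(O[Si](C(C)C)(C(C)C)C(C)C)c2)c(O)c1CC=C(C)C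
A5 | alternative 3 | 7-methylene-8,8-dimethyl-1,5-diprenyl bicyclic trione with bis(triisopropylsilyl)-protected 3-aroyl group (formed as the racemate; one enantiomer shown) | C=C1C[C@]2(CC=C(C)C)C(=O)[C@@](CC=C(C)C)(C(=O)C(C(=O)c3ccc(O[Si](C(C)C)(C(C)C)C(C)C)c(O[Si](C(C)C)(C(C)C)C(C)C)c3)=C2O)C1(C)C
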